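**Plan**
1. Retrosynthesis: the ring B CH2OH is traced back to a methyl ester and the C6' prenyl ether to a phenol. Ring B is then cut at C2'–C3', C3'–C4', C5'–C6' and C6'–C1' into a vinylketene and methoxyethyne. Last, the enol ether C1'–O bond and the ring A prenyl ether are cut.
2. Enabling feature: ring A is the benzoate ring (C1 CO2Me, C2 O-prenyl, C4 CH3, C6 ether oxygen) and ring B the benzyl alcohol ring (C1' ether oxygen, C2' CH2OH, C4' OCH3, C6' O-prenyl). The C4' and C6' oxygens of ring B are meta with C5'–H between them, the pattern left when a vinylketene (C6', C3', C2', C1') combines with an oxygenated terminal alkyne (C4', C5').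
3. Forward: ring A is bought and mono-prenylated. Its free phenol then takes up C1', C2', the future CH2OH carbon, C6' and C3' as an acetoacetate-derived enol ether, and diazo transfer at C3' prepares the Wolff rearrangement.
4. Ring B is grown onto the ring A oxygen in one photochemical and thermal cascade with methoxyethyne, which delivers C4'–OCH3 ready-made. Prenylation of the new C6' phenol and reduction of the less hindered ester finish the target.
5. Stereochemistry: the target has no stereocentre and no stereogenic double bond. The enol ether geometry and the transient sp3 centres of the cascade disappear on aromatisation.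

Key step: step 7

Assumption: each alkoxy- or aryloxymethylene compound is drawn and named as the isomer with the ether oxygen cis to the methyl ester; an E/Z mixture would serve equally, because this double bond becomes part of ring B.

**Step 1**
Reactants: 1 methyl 2,6-dihydroxy-4-methylbenzoate; 2 prenyl bromide (1-bromo-3-methylbut-2-ene)
Product: 3 methyl 2-hydroxy-4-methyl-6-[(3-methylbut-2-en-1-yl)oxy]benzoate
Conditions: 2 (1.0 equiv), K2CO3 (1.1 equiv), acetone, 40 °C; mono-ether separated from diether and recovered 1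
Reagents that add atoms: prenyl bromide (2), CC(C)=CCBr
Why: Williamson ether synthesis on a symmetric diol, so only the degree of alkylation has to be controlled; after the first alkylation the remaining hydroxyl is chelated to the ester carbonyl and less acidic, which should slow the second alkylation.

**Step 2**
Reactants: 4 methyl acetoacetate; 5 trimethyl orthoformate
Product: 6 methyl (2Z)-2-(methoxymethylidene)-3-oxobutanoate
Conditions: HC(OMe)3 (1.2 equiv), Ac2O (2.2 equiv), 120 °C, MeOAc and AcOH distilled off; vacuum distillation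
Reagents that add atoms: trimethyl orthoformate (5), COC(OC)OC
Why: Claisen-type alkoxymethylenation of an active methylene compound with an orthoester, driven by acetylation of the liberated methanol.

**Step 3**
Reactants: 3 methyl 2-hydroxy-4-methyl-6-[(3-methylbut-2-en-1-yl)oxy]benzoate; 6 methyl (2Z)-2-(methoxymethylidene)-3-oxobutanoate
Product: 7 methyl 2-{[(1Z)-2-(methoxycarbonyl)-3-oxobut-1-en-1-yl]oxy}-4-methyl-6-[(3-methylbut-2-en-1-yl)oxy]benzoate
Conditions: 6 (2 equiv), Cs2CO3 (10 mol%), toluene, reflux through a Soxhlet thimble of 4 Å molecular sieves (MeOH removal)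
Reagents that add atoms: methyl (2Z)-2-(methoxymethylidene)-3-oxobutanoate (6), CO/C=C(/C(C)=O)C(=O)OC
Why: vinylic nucleophilic substitution (addition–elimination) of the phenoxide at the doubly activated methoxymethylene carbon; the exchange is an equilibrium and should be pulled to the aryl enol ether by trapping methanol, and all esters are methyl esters so alkoxide exchange is degenerate.

**Step 4**
Reactants: 7 methyl 2-{[(1Z)-2-(methoxycarbonyl)-3-oxobut-1-en-1-yl]oxy}-4-methyl-6-[(3-methylbut-2-en-1-yl)oxy]benzoate
Product: 8 methyl 2-{[(1Z)-6,6,6-trifluoro-2-(methoxycarbonyl)-3,5-dioxohex-1-en-1-yl]oxy}-4-methyl-6-[(3-methylbut-2-en-1-yl)oxy]benzoate (used crude)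
Conditions: LiN(SiMe3)2 (1.1 equiv), THF, −78 °C; CF3CO2CH2CF3 (1.2 equiv), −78 °C, 10 min; 5% aq. HCl work-up
Reagents that add atoms: 2,2,2-trifluoroethyl trifluoroacetate, O=C(OCC(F)(F)F)C(F)(F)F
Why: kinetic enolisation at the acetyl methyl group, the only enolisable position, followed by Claisen condensation with the activated trifluoroacetate; the hindered amide base at −78 °C should deprotonate faster than it adds to the enol ether carbon.

**Step 5**
Reactants: 8 methyl 2-{[(1Z)-6,6,6-trifluoro-2-(methoxycarbonyl)-3,5-dioxohex-1-en-1-yl]oxy}-4-methyl-6-[(3-methylbut-2-en-1-yl)oxy]benzoate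
Product: 9 methyl 2-{[(1Z)-4-diazo-2-(methoxycarbonyl)-3-oxobut-1-en-1-yl]oxy}-4-methyl-6-[(3-methylbut-2-en-1-yl)oxy]benzoate
Conditions: MsN3 (1.5 equiv), Et3N (1.5 equiv), H2O (1 equiv), MeCN, 25 °C
Reagents that add atoms: methanesulfonyl azide, CS(=O)(=O)N=[N+]=[N-]
Why: deacylative (detrifluoroacetylative) Regitz diazo transfer; the methylene between the two ketones takes up the diazo group and the trifluoroacetyl group leaves with the sulfonamide, which avoids exposing the electron-poor alkene to diazomethane.

**Step 6**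
Reactants: 10 chloroacetaldehyde dimethyl acetal (2-chloro-1,1-dimethoxyethane)
Product: 11 methoxyethyne
Conditions: NaNH2 (3 equiv), liquid NH3, −33 °C; NH3 evaporated; cold brine, −70 °C; distilled (bp about 23 °C) into cold ClCH2CH2Cl
Reagents that add atoms: none
Why: twofold base-induced elimination (methanol, then HCl) as in the standard preparation of alkoxyethynes; the third equivalent of amide holds the product as its sodium acetylide until the cold aqueous quench.

**Step 7**
Reactants: 9 methyl 2-{[(1Z)-4-diazo-2-(methoxycarbonyl)-3-oxobut-1-en-1-yl]oxy}-4-methyl-6-[(3-methylbut-2-en-1-yl)oxy]benzoate; 11 methoxyethyne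
Product: 16 methyl 2-[2-hydroxy-4-methoxy-6-(methoxycarbonyl)phenoxy]-4-methyl-6-[(3-methylbut-2-en-1-yl)oxy]benzoate, via aryloxy vinylketene 12 (not isolated), via 4-alkenyl-3-methoxycyclobutenone 13 (not isolated), via dienylketene 14 (not isolated), via cyclohexa-2,4-dienone 15 (not isolated)
Conditions: 11 (4 equiv), ClCH2CH2Cl (0.05 M), hν 365 nm (LED, sealed Pyrex tube), 15 °C; then 80 °C
Reagents that add atoms: methoxyethyne (11), COC#C
Why: Danheiser benzannulation in its photochemical Wolff variant: excitation of 9 expels N2 and the alkenyl group shifts to the former diazo carbon (C2'–C3'), giving vinylketene 12; its ketene carbon (the future C6') is attacked by the nucleophilic CH carbon of 11 (C5') while the methoxy-bearing carbon (C4') bonds to C3', so a [2+2] cycloaddition gives cyclobutenone 13. Light or the 80 °C stage should open 13 by a conrotatory 4π electrocyclic reaction to dienylketene 14, a disrotatory 6π electrocyclisation between C6' and the aryloxy-bearing C1' closes ring B as dienone 15, and enolisation gives phenol 16. The closest known reactions are the same annulations of α'-diazo enones with alkoxy- and siloxyalkynes to resorcinol monoethers; a vinylketene carrying both a β-aryloxy donor and an α-ester acceptor has not been used in them, which is why this step is ranked as the riskiest. No stereocentre survives: the sp3 centres of 13 and 15 and the enol ether geometry are erased on aromatisation. The required regiochemistry (methoxy on C4', free hydroxyl on C6') follows from the polarisation of the ynol ether toward the electrophilic ketene carbon, the Z enol ether keeps the aryloxy group on the outside of the triene terminus during the 6π closure, and irradiation at 365 nm, where only the diazo enone absorbs, should spare the aryl prenyl ether.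

**Step 8**
Reactants: 16 methyl 2-[2-hydroxy-4-methoxy-6-(methoxycarbonyl)phenoxy]-4-methyl-6-[(3-methylbut-2-en-1-yl)oxy]benzoate; 2 prenyl bromide
Product: 17 methyl 2-{4-methoxy-2-(methoxycarbonyl)-6-[(3-methylbut-2-en-1-yl)oxy]phenoxy}-4-methyl-6-[(3-methylbut-2-en-1-yl)oxy]benzoate
Conditions: 2 (1.3 equiv), K2CO3 (2 equiv), DMF, 25 °C
Reagents that add atoms: prenyl bromide (2), CC(C)=CCBr
Why: Williamson ether synthesis; the C6' hydroxyl is the only free phenol and is not chelated to an ester, so O-alkylation should be fast under mild carbonate conditions.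

**Step 9**
Reactants: 17 methyl 2-{4-methoxy-2-(methoxycarbonyl)-6-[(3-methylbut-2-en-1-yl)oxy]phenoxy}-4-methyl-6-[(3-methylbut-2-en-1-yl)oxy]benzoate
Product: 18 methyl 2-{2-(hydroxymethyl)-4-methoxy-6-[(3-methylbut-2-en-1-yl)oxy]phenoxy}-4-methyl-6-[(3-methylbut-2-en-1-yl)oxy]benzoate (CNP0561346.0)
Conditions: LiBH4 (2 equiv), THF, 0 to 40 °C; H2O quench
Reagents that add atoms: none
Why: chemoselective hydride reduction of an ester; the ring A ester is flanked by two ortho oxygen substituents, twisted out of conjugation and shielded, whereas the ring B ester has only one ortho substituent and should be reduced first; the prenyl ethers are inert to borohydride.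

**Compound list**
1 | methyl 2,6-dihydroxy-4-methylbenzoate | COC(=O)c1c(O)cc(C)cc1O | starting material
2 | prenyl bromide (1-bromo-3-methylbut-2-ene) | CC(C)=CCBr | starting material
3 | methyl 2-hydroxy-4-methyl-6-[(3-methylbut-2-en-1-yl)oxy]benzoate | COC(=O)c1c(O)cc(C)cc1OCC=C(C)C | intermediate
4 | methyl acetoacetate (methyl 3-oxobutanoate) | COC(=O)CC(C)=O | starting material
5 | trimethyl orthoformate | COC(OC)OC | starting material
6 | methyl (2Z)-2-(methoxymethylidene)-3-oxobutanoate | CO/C=C(/C(C)=O)C(=O)OC | intermediate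
7 | methyl 2-{[(1Z)-2-(methoxycarbonyl)-3-oxobut-1-en-1-yl]oxy}-4-methyl-6-[(3-methylbut-2-en-1-yl)oxy]benzoate | COC(=O)c1c(OCC=C(C)C)cc(C)cc1O/C=C(/C(C)=O)C(=O)OC | intermediate
8 | methyl 2-{[(1Z)-6,6,6-trifluoro-2-(methoxycarbonyl)-3,5-dioxohex-1-en-1-yl]oxy}-4-methyl-6-[(3-methylbut-2-en-1-yl)oxy]benzoate | COC(=O)c1c(OCC=C(C)C)cc(C)cc1O/C=C(/C(=O)CC(=O)C(F)(F)F)C(=O)OC | intermediate
9 | methyl 2-{[(1Z)-4-diazo-2-(methoxycarbonyl)-3-oxobut-1-en-1-yl]oxy}-4-methyl-6-[(3-methylbut-2-en-1-yl)oxy]benzoate | COC(=O)c1c(OCC=C(C)C)cc(C)cc1O/C=C(/C(=O)C=[N+]=[N-])C(=O)OC | intermediate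
10 | chloroacetaldehyde dimethyl acetal (2-chloro-1,1-dimethoxyethane) | COC(CCl)OC | starting material
11 | methoxyethyne | COC#C | intermediate
12 | methyl 2-{[(1Z)-2-(methoxycarbonyl)-4-oxobuta-1,3-dien-1-yl]oxy}-4-methyl-6-[(3-methylbut-2-en-1-yl)oxy]benzoate (vinylketene) | COC(=O)c1c(OCC=C(C)C)cc(C)cc1O/C=C(/C=C=O)C(=O)OC | intermediate
13 | methyl 2-{[(1Z)-2-(2-methoxy-4-oxocyclobut-2-en-1-yl)-2-(methoxycarbonyl)ethenyl]oxy}-4-methyl-6-[(3-methylbut-2-en-1-yl)oxy]benzoate (racemic cyclobutenone) | COC(=O)c1c(OCC=C(C)C)cc(C)cc1O/C=C(/C1C(=O)C=C1OC)C(=O)OC | intermediate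
14 | methyl 2-{[(1Z,3E)-4-methoxy-2-(methoxycarbonyl)-6-oxohexa-1,3,5-trien-1-yl]oxy}-4-methyl-6-[(3-methylbut-2-en-1-yl)oxy]benzoate (dienylketene) | COC(=O)c1c(OCC=C(C)C)cc(C)cc1O/C=C(/C=C(OC)\C=C=O)C(=O)OC | intermediate
15 | methyl 2-{[4-methoxy-2-(methoxycarbonyl)-6-oxocyclohexa-2,4-dien-1-yl]oxy}-4-methyl-6-[(3-methylbut-2-en-1-yl)oxy]benzoate (racemic dienone) | COC(=O)c1c(OCC=C(C)C)cc(C)cc1OC1C(=O)C=C(OC)C=C1C(=O)OC | intermediate
16 | methyl 2-[2-hydroxy-4-methoxy-6-(methoxycarbonyl)phenoxy]-4-methyl-6-[(3-methylbut-2-en-1-yl)oxy]benzoate | COC(=O)c1c(OCC=C(C)C)cc(C)cc1Oc1c(C(=O)OC)cc(OC)cc1O | intermediate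
17 | methyl 2-{4-methoxy-2-(methoxycarbonyl)-6-[(3-methylbut-2-en-1-yl)oxy]phenoxy}-4-methyl-6-[(3-methylbut-2-en-1-yl)oxy]benzoate | COC(=O)c1c(OCC=C(C)C)cc(C)cc1Oc1c(C(=O)OC)cc(OC)cc1OCC=C(C)C | intermediate
18 | methyl 2-{2-(hydroxymethyl)-4-methoxy-6-[(3-methylbut-2-en-1-yl)oxy]phenoxy}-4-methyl-6-[(3-methylbut-2-en-1-yl)oxy]benzoate | COC(=O)c1c(OCC=C(C)C)cc(C)cc1Oc1c(CO)cc(OC)cc1OCC=C(C)C | target

**Step count**
Total: 9 steps. Longest linear sequence: 7 steps (1 → 3 → 7 → 8 → 9 → 16 → 17 → 18); steps 2 and 6 are side branches.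

**Steps most likely to fail**

Step 7. The excited diazo enone or its carbene may be diverted before the Wolff shift, by ylide formation with the neighbouring aryloxy or ester oxygen or by cyclopropanation of a prenyl alkene. The donor–acceptor vinylketene may also oligomerise or acylate the product phenol faster than it adds to the alkyne. In the fallback ring B is brought in as a finished arene and the C1'–O bond is made by an Ullmann coupling. Commercial methyl 3,5-dihydroxybenzoate would be brominated beside the ester (NBS, MeCN, 0 °C) to methyl 2-bromo-3,5-dihydroxybenzoate F1. One equivalent of 2 with KHCO3 in DMF should alkylate the more acidic hydroxyl next to bromine, giving methyl 2-bromo-5-hydroxy-3-[(3-methylbut-2-en-1-yl)oxy]benzoate F2, with the regioisomer removed by chromatography. MeI and K2CO3 would then give methyl 2-bromo-5-methoxy-3-[(3-methylbut-2-en-1-yl)oxy]benzoate F3. Coupling of F3 with phenol 3 (CuI, picolinic acid, K3PO4, DMSO, 90 °C) sets out from 3 and comes back to the route at 17.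

Step 4. The amide base or the enolate may add to the doubly activated aryloxymethylene carbon and expel the aryloxide, or the enolate may condense with a second molecule, before C-trifluoroacetylation takes place. In the fallback the diazo ketone is made by acylating diazomethane with an acid chloride instead of by diazo transfer. tert-Butyl methyl malonate, HC(OMe)3 and Ac2O would give 1-tert-butyl 3-methyl (2E)-2-(methoxymethylidene)propanedioate F4. Exchange with phenol 3 under the conditions of step 3 would give 1-tert-butyl 3-methyl (2E)-2-({2-(methoxycarbonyl)-5-methyl-3-[(3-methylbut-2-en-1-yl)oxy]phenoxy}methylidene)propanedioate F5. TMSOTf and 2,6-lutidine (CH2Cl2, 0 °C, then water) would remove the tert-butyl group without the protic acid that endangers the prenyl ether, giving (2Z)-3-{2-(methoxycarbonyl)-5-methyl-3-[(3-methylbut-2-en-1-yl)oxy]phenoxy}-2-(methoxycarbonyl)prop-2-enoic acid F6. (COCl)2 with catalytic DMF would give methyl 2-{[(1E)-3-chloro-2-(methoxycarbonyl)-3-oxoprop-1-en-1-yl]oxy}-4-methyl-6-[(3-methylbut-2-en-1-yl)oxy]benzoate F7, and excess CH2N2 in Et2O at 0 °C would acylate to the diazo ketone. This fallback sets out from 3 and comes back at 9.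

Step 3. The exchange is an equilibrium that leans toward the methyl enol ether, and the chelated, ester-flanked phenol may add too slowly for methanol removal to pull it over. The fallback is an irreversible vinylic substitution with chloride as leaving group. Compound 6 would be hydrolysed (1 M NaOH, 0 °C, then dilute HCl) to methyl (2Z)-2-(hydroxymethylidene)-3-oxobutanoate F8. (COCl)2 with catalytic DMF would convert it into the vinylogous acid chloride methyl (2Z)-2-(chloromethylidene)-3-oxobutanoate F9. Phenol 3 with K2CO3 in MeCN at 25 °C should then displace chloride by addition–elimination. This fallback sets out from 6 (with 3) and comes back at 7.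

**Further compounds**
F1 | step 7 | methyl 2-bromo-3,5-dihydroxybenzoate | COC(=O)c1cc(O)cc(O)c1Br
F2 | step 7 | methyl 2-bromo-5-hydroxy-3-[(3-methylbut-2-en-1-yl)oxy]benzoate | COC(=O)c1cc(O)cc(OCC=C(C)C)c1Br
F3 | step 7 | methyl 2-bromo-5-methoxy-3-[(3-methylbut-2-en-1-yl)oxy]benzoate | COC(=O)c1cc(OC)cc(OCC=C(C)C)c1Br
F4 | step 4 | 1-tert-butyl 3-methyl (2E)-2-(methoxymethylidene)propanedioate | CO/C=C(\C(=O)OC)C(=O)OC(C)(C)C
F5 | step 4 | 1-tert-butyl 3-methyl (2E)-2-({2-(methoxycarbonyl)-5-methyl-3-[(3-methylbut-2-en-1-yl)oxy]phenoxy}methylidene)propanedioate | COC(=O)c1c(OCC=C(C)C)cc(C)cc1O/C=C(/C(=O)OC(C)(C)C)C(=O)OC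
F6 | step 4 | (2Z)-3-{2-(methoxycarbonyl)-5-methyl-3-[(3-methylbut-2-en-1-yl)oxy]phenoxy}-2-(methoxycarbonyl)prop-2-enoic acid | COC(=O)c1c(OCC=C(C)C)cc(C)cc1O/C=C(/C(O)=O)C(=O)OC
F7 | step 4 | methyl 2-{[(1E)-3-chloro-2-(methoxycarbonyl)-3-oxoprop-1-en-1-yl]oxy}-4-methyl-6-[(3-methylbut-2-en-1-yl)oxy]benzoate | COC(=O)c1c(OCC=C(C)C)cc(C)cc1O/C=C(/C(Cl)=O)C(=O)OC
F8 | step 3 | methyl (2Z)-2-(hydroxymethylidene)-3-oxobutanoate | O/C=C(/C(C)=O)C(=O)OC
F9 | step 3 | methyl (2Z)-2-(chloromethylidene)-3-oxobutanoate | Cl/C=C(/C(C)=O)C(=O)OC
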